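The constants used here were drawn at random within sensible limits; the flask was simulated.

If you compare the rates at one moment and then ask how that comparison drifts, you get a ladder of times for this flask.

substrate 0.25 M (in portions, 4); gas 33 mM (held); free catalyst 2.5 mM; second catalyst 6.2 mM; time 5.0 d; the portions of substrate follow each other after 12 min, the first at the start

    second catalyst ⇌ dormant form (K1 = 12, k1 = 0.010 min⁻¹)
    gas ⇌ reagent, rate k2*(csat - [reagent]) (k2 = 0.088 min⁻¹, csat = 33 mM)
    reagent + second catalyst + intermediate → second catalyst + product (k3 = 230 L² mol⁻² min⁻¹)
    substrate + free catalyst → free catalyst + intermediate (k4 = 180 L mol⁻¹ min⁻¹)

- which holds at 5.0 d: what has brought the reaction to rest, or that it has not come to rest (forward and back rates have come level / no working catalyst is left / it is still moving / all of the substrate has reacted)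
- product at 5.0 d, in percent of the substrate charged

- at the start none of reagent is dissolved
- the reaction counts as stopped when no species that holds the substrate changes by six tenths of a point or more over the second half of the time
- run time (flask): 5.0 d

Take the steps from fastest to slowest, and write each amount as a fraction of its charge.

1. Free catalyst comes out of its step unchanged, so substrate decays pseudo-first-order with a lifetime of 2.22 min. That is shorter than the 12 min between portions, so 0.449% of a portion is reckoned to be still substrate when the next arrives.

2. Reagent refills from the held gas with a time of 11.4 min. At its fastest, this passage supplies as much reagent as the whole charge of substrate needs in 86.1 min, which is far less than the run.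

3. Second catalyst and dormant form relax towards each other in 92.3 min. This is slower than the refill. Once they have settled, the working fraction of second catalyst is 7.69%.

4. With reagent at saturation and second catalyst at that fraction, the intermediate fraction falls by a factor e in 4.60 h. Call this the drain time. In that late stretch it belongs to the rate-limiting step, being the longest on this ladder.

5. The run lasts 26.1 drain times, and no back step returns product. So I commit to all of the substrate has reacted, with product at >99.9%.

The forecast gives all of the substrate has reacted and 100%, and says of the second catalyst “it is never lost because the dormant form is reversible”.

The simulation gives all of the substrate has reacted, with product at 100%. In this flask at 2.50 d, second catalyst stood at 7.69% of its charge. In this flask, 1.00 d is 5.21 drain times, for which the reckoning gives 0.545% of the charge still to become product, and product then stood at 99.9%, slightly ahead of that reckoning. In the neighbouring flask with 0.025 M of second catalyst, the drain time is 1.14 h, so its run lasts 105 drain times, and its product reached 100%.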